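**Plan**
1. Retrosynthesis: the two benzyl groups (ring A 2‑O‑benzyl ether, ring B benzyl ester) are put back first. The bond between ring A C6 and the side‑chain CH2 is cut next, giving a bromo depside and 1‑chlorononan‑2‑one. The depside C(=O)–O bond is cut last, giving a 6‑bromosalicylic acid and benzyl orsellinate.
2. Forward: ring A is built from 1‑bromo‑3,5‑dimethoxybenzene (formylation, chelation‑controlled mono‑demethylation, benzylation, oxidation) and ring B from orsellinic acid. The depside ester is formed at the 4‑OH of ring B, the C9 keto chain is joined by a nickel‑catalysed electroreductive cross‑electrophile coupling, and hydrogenolysis ends the route.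
3. Enabling feature: C6 of ring A lies ortho to the depside carbonyl on C1 and meta to the oxygens on C2 and C4, so its C–Br bond is electron‑poor and carbonyl‑assisted towards Ni(0). C1 of the chain is alpha to the C2 ketone, so its C–Cl bond is an activated alkyl halide.
4. The bromine is also a placeholder: the free 2‑oxoalkyl benzoic acid, which would close to a 3‑heptylisocoumarin on carboxyl activation, is never made.
5. Stereochemistry: none has to be set.

Key step: step 8

Remark: the target has no stereocentre or other stereogenic element, so it is a single achiral compound and no enantiocontrol is required.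

**Step 1**
Reactants: 1 1‑bromo‑3,5‑dimethoxybenzene
Product: 3 2‑bromo‑4,6‑dimethoxybenzaldehyde, via aryl iminium dichlorophosphate 2 (not isolated)
Conditions: POCl3, DMF, 0 → 90 °C; then ice/H2O
Reagents that add atoms: N,N‑dimethylformamide CN(C)C=O; water O
Why: Vilsmeier–Haack formylation should take place para to one methoxy group and ortho to the other (next to bromine) rather than at the carbon flanked by both methoxy groups, as is usual for 1,3‑dimethoxyarenes.

**Step 2**
Reactants: 3 2‑bromo‑4,6‑dimethoxybenzaldehyde
Product: 5 2‑bromo‑6‑hydroxy‑4‑methoxybenzaldehyde, via aryloxydichloroborane 4 (not isolated)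
Conditions: BCl3, CH2Cl2, −78 → 0 °C; then H2O
Reagents that add atoms: none
Why: Chelation‑controlled Lewis‑acid ether cleavage should remove only the methyl group of the methoxy ortho to the formyl group, because boron bound to the carbonyl oxygen activates that ether alone and leaves the para methoxy untouched.

**Step 3**
Reactants: 5 2‑bromo‑6‑hydroxy‑4‑methoxybenzaldehyde
Product: 6 2‑(benzyloxy)‑6‑bromo‑4‑methoxybenzaldehyde
Conditions: BnBr, K2CO3, DMF, rt
Reagents that add atoms: benzyl bromide BrCc1ccccc1
Why: Williamson ether synthesis on the acidic ortho‑formyl phenol should be clean, and the benzyl ether can be removed at the end together with the benzyl ester.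

**Step 4**
Reactants: 6 2‑(benzyloxy)‑6‑bromo‑4‑methoxybenzaldehyde
Product: 7 2‑(benzyloxy)‑6‑bromo‑4‑methoxybenzoic acid
Conditions: NaClO2, NaH2PO4, 2‑methyl‑2‑butene, t‑BuOH/THF/H2O, rt
Reagents that add atoms: sodium chlorite [Na+].[O-]Cl=O
Why: Pinnick oxidation should convert the hindered aldehyde into the acid without touching the aryl bromide or the benzyl ether, the alkene scavenging hypochlorous acid before it can chlorinate the electron‑rich ring.

**Step 5**
Reactants: 8 orsellinic acid (2,4‑dihydroxy‑6‑methylbenzoic acid)
Product: 9 benzyl 2,4‑dihydroxy‑6‑methylbenzoate (benzyl orsellinate)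
Conditions: BnBr, KHCO3, DMF, rt → 40 °C
Reagents that add atoms: benzyl bromide BrCc1ccccc1
Why: Carboxylate O‑alkylation should be chemoselective because hydrogen carbonate deprotonates only the carboxylic acid and not the phenols, and the mild temperature avoids decarboxylation.

**Step 6**
Reactants: 7 2‑(benzyloxy)‑6‑bromo‑4‑methoxybenzoic acid; 9 benzyl 2,4‑dihydroxy‑6‑methylbenzoate
Product: 11 benzyl 4‑{[2‑(benzyloxy)‑6‑bromo‑4‑methoxybenzoyl]oxy}‑2‑hydroxy‑6‑methylbenzoate, via aroyl trifluoroacetate mixed anhydride 10 (not isolated)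
Conditions: TFAA, toluene, rt; aq. NaHCO3 work‑up
Reagents that add atoms: none
Why: Mixed‑anhydride esterification with trifluoroacetic anhydride is the standard depside‑forming reaction for 2,6‑disubstituted benzoic acids, and it should acylate the free 4‑OH of 9 because the 2‑OH is held in a hydrogen bond to the benzyl ester carbonyl.

**Step 7**
Reactants: 12 heptylmagnesium bromide; 13 2‑chloro‑N‑methoxy‑N‑methylacetamide
Product: 15 1‑chlorononan‑2‑one, via magnesium hemiaminal chelate 14 (not isolated)
Conditions: THF, −78 → 0 °C; then 1 M HCl, 0 °C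
Reagents that add atoms: none
Why: Weinreb ketone synthesis should stop at the stable five‑membered magnesium chelate, so that the chloromethyl ketone is released only on acidic work‑up and neither over‑addition nor displacement of chloride occurs.

**Step 8**
Reactants: 11 benzyl 4‑{[2‑(benzyloxy)‑6‑bromo‑4‑methoxybenzoyl]oxy}‑2‑hydroxy‑6‑methylbenzoate; 15 1‑chlorononan‑2‑one
Product: 16 benzyl 4‑{[2‑(benzyloxy)‑4‑methoxy‑6‑(2‑oxononyl)benzoyl]oxy}‑2‑hydroxy‑6‑methylbenzoate
Conditions: NiBr2(bpy) (10 mol%), n‑Bu4NBF4, DMF, 50 °C, undivided cell, sacrificial Zn anode, Ni‑foam cathode, constant current (ca. 2.2 F per mol of 11); 15 (2 equiv) added slowly by syringe pump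
Reagents that add atoms: none
Why: Cathodically formed Ni(0)(bpy) should insert into the C6–Br bond of ring A, the aryl–nickel species should be reduced and then take up the C1–Cl bond of 15, and reductive elimination from the aryl(2‑oxoalkyl)nickel intermediate should form the C(sp2)–C(sp3) bond while Zn2+ from the anode balances the halide released. The closest known reaction type is the nickel–bipyridine‑catalysed electroreductive cross‑coupling of aryl halides with α‑chloro ketones at a sacrificial anode, a cross‑electrophile coupling. No ring is closed and no stereocentre is formed. The step needs cross‑coupling to win over biaryl formation, 1,4‑diketone formation and hydrodebromination; slow addition of the more easily reduced chloro ketone and the persistence of the ortho‑substituted, carbonyl‑coordinated aryl–nickel species should secure this. The position of chlorine fixes the site of arylation at C1 of the nonanone, so the C3 methylene cannot compete as it would in an enolate arylation. The base‑free medium should spare the twisted aryl ester, both benzyl groups and the hydrogen‑bonded phenol, and it delivers the ketone without an enolate that could close onto the ester carbonyl.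

**Step 9**
Reactants: 16 benzyl 4‑{[2‑(benzyloxy)‑4‑methoxy‑6‑(2‑oxononyl)benzoyl]oxy}‑2‑hydroxy‑6‑methylbenzoate
Product: 17 2‑hydroxy‑4‑{[2‑hydroxy‑4‑methoxy‑6‑(2‑oxononyl)benzoyl]oxy}‑6‑methylbenzoic acid (target)
Conditions: H2 (1 atm), 10% Pd/C, EtOAc, rt
Reagents that add atoms: none
Why: Catalytic hydrogenolysis should cleave the aryl benzyl ether and the benzyl ester in one operation under neutral conditions that leave the dialkyl‑type ketone and the depside ester intact.

**Compound list**
1 | 1‑bromo‑3,5‑dimethoxybenzene | COc1cc(Br)cc(OC)c1 | starting material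
2 | (2‑bromo‑4,6‑dimethoxybenzylidene)dimethyliminium dichlorophosphate | C[N+](C)=Cc1c(Br)cc(OC)cc1OC.[O-]P(=O)(Cl)Cl | intermediate
3 | 2‑bromo‑4,6‑dimethoxybenzaldehyde | O=Cc1c(Br)cc(OC)cc1OC | intermediate
4 | (3‑bromo‑2‑formyl‑5‑methoxyphenoxy)dichloroborane | O=Cc1c(Br)cc(OC)cc1OB(Cl)Cl | intermediate
5 | 2‑bromo‑6‑hydroxy‑4‑methoxybenzaldehyde | O=Cc1c(Br)cc(OC)cc1O | intermediate
6 | 2‑(benzyloxy)‑6‑bromo‑4‑methoxybenzaldehyde | O=Cc1c(Br)cc(OC)cc1OCc1ccccc1 | intermediate
7 | 2‑(benzyloxy)‑6‑bromo‑4‑methoxybenzoic acid | O=C(O)c1c(Br)cc(OC)cc1OCc1ccccc1 | intermediate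
8 | orsellinic acid (2,4‑dihydroxy‑6‑methylbenzoic acid) | Cc1cc(O)cc(O)c1C(=O)O | starting material
9 | benzyl 2,4‑dihydroxy‑6‑methylbenzoate | Cc1cc(O)cc(O)c1C(=O)OCc1ccccc1 | intermediate
10 | 2‑(benzyloxy)‑6‑bromo‑4‑methoxybenzoic trifluoroacetic anhydride | O=C(OC(=O)C(F)(F)F)c1c(Br)cc(OC)cc1OCc1ccccc1 | intermediate
11 | benzyl 4‑{[2‑(benzyloxy)‑6‑bromo‑4‑methoxybenzoyl]oxy}‑2‑hydroxy‑6‑methylbenzoate | COc1cc(Br)c(C(=O)Oc2cc(C)c(C(=O)OCc3ccccc3)c(O)c2)c(OCc2ccccc2)c1 | intermediate
12 | heptylmagnesium bromide | CCCCCCC[Mg]Br | starting material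
13 | 2‑chloro‑N‑methoxy‑N‑methylacetamide | CON(C)C(=O)CCl | starting material
14 | bromomagnesium 1‑chloro‑2‑[methoxy(methyl)amino]nonan‑2‑olate | CCCCCCCC(CCl)(O[Mg]Br)N(C)OC | intermediate
15 | 1‑chlorononan‑2‑one | CCCCCCCC(=O)CCl | intermediate
16 | benzyl 4‑{[2‑(benzyloxy)‑4‑methoxy‑6‑(2‑oxononyl)benzoyl]oxy}‑2‑hydroxy‑6‑methylbenzoate | CCCCCCCC(=O)Cc1cc(OC)cc(OCc2ccccc2)c1C(=O)Oc1cc(C)c(C(=O)OCc2ccccc2)c(O)c1 | intermediate
17 | 2‑hydroxy‑4‑{[2‑hydroxy‑4‑methoxy‑6‑(2‑oxononyl)benzoyl]oxy}‑6‑methylbenzoic acid | CCCCCCCC(=O)Cc1cc(OC)cc(O)c1C(=O)Oc1cc(C)c(C(=O)O)c(O)c1 | target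

**Total step count:** 9
**Longest linear sequence:** 7 steps (steps 1, 2, 3, 4, 6, 8, 9)

**Steps most likely to fail**

Step 8. The aryl–nickel intermediate may be protonated by the phenolic OH (hydrodebromination), the two halides may homocouple, the chloro ketone may be reduced directly at the cathode, or Zn2+ may promote enol lactonisation of the product onto the ester with loss of the ring B phenol. Fallback: setting out from 11, a Sonogashira coupling with non‑1‑yne (PdCl2(PPh3)2, CuI, Et3N, DMF, 60 °C) should give benzyl 4‑{[2‑(benzyloxy)‑4‑methoxy‑6‑(non‑1‑yn‑1‑yl)benzoyl]oxy}‑2‑hydroxy‑6‑methylbenzoate F1. Gold(III)‑catalysed hydration assisted by the neighbouring ester carbonyl (NaAuCl4 cat., wet 1,4‑dioxane, rt) should follow: the carbonyl oxygen adds 6‑endo to the alkyne carbon remote from the ring, and water reopens the cyclic oxocarbenium at the acyl carbon. This restores the ester, places the ketone on the carbon beta to the ring, and comes back to the route at 16.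

Step 6. Acyl transfer may stall at the doubly ortho‑substituted acyl carbon, the phenol may be trifluoroacetylated instead, or the acid medium may cost the benzyl ether. Fallback: setting out from 7, 1‑chloro‑N,N,2‑trimethylprop‑1‑en‑1‑amine (CH2Cl2, 0 °C → rt) should give 2‑(benzyloxy)‑6‑bromo‑4‑methoxybenzoyl chloride F2 under neutral conditions. F2 is then added to the monosodium phenoxide of 9 (NaH, 1.0 equiv, THF, 0 °C), in which only the more acidic, non‑chelated 4‑OH is deprotonated. This replaces acid‑promoted activation of the acid by base‑promoted activation of the nucleophile and comes back to the route at 11.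

Step 9. Cleavage of the hindered aryl benzyl ether may be incomplete, the ketone may be over‑reduced on prolonged exposure, or the freed keto depside may lactonise during isolation. Fallback: setting out from 16, non‑reductive Lewis‑acid debenzylation (BCl3, pentamethylbenzene as cation scavenger, CH2Cl2, −78 °C) should remove both benzyl groups and lead directly to 17; no new compound is formed on the way (F0).

**Further compounds**
F1 | step 8 | benzyl 4‑{[2‑(benzyloxy)‑4‑methoxy‑6‑(non‑1‑yn‑1‑yl)benzoyl]oxy}‑2‑hydroxy‑6‑methylbenzoate | CCCCCCCC#Cc1cc(OC)cc(OCc2ccccc2)c1C(=O)Oc1cc(C)c(C(=O)OCc2ccccc2)c(O)c1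
F2 | step 6 | 2‑(benzyloxy)‑6‑bromo‑4‑methoxybenzoyl chloride | O=C(Cl)c1c(Br)cc(OC)cc1OCc1ccccc1
F0 | step 9 | none | none
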